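Ring B, the hydroxyquinone (C1′ on chroman C3, C3′ prenyl, C6′ H), is built as a benzene ring from two open-chain pieces and oxidised last. The key step is a Diels–Alder reaction with aromatisation between an acyclic 1-ethoxy-1,3-bis(silyloxy)diene, which carries the finished (R)-chroman on its terminal carbon and the prenyl group on C2, and 3-butyn-2-one. In one operation it forms the C1′–C6′ and C4′–C5′ bonds, closes ring B and places all its substituents, exploiting the oxygens on C2′ and C4′ that flank C3′, the pattern of a β-keto ester. Dakin oxidation then exchanges the C5′ acetyl group for oxygen, and air gives the quinone.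

Key step: step 12

Assumption: carbonate 3 and ester 14 are taken as purchasable; each is otherwise one step from 2-methylbut-3-en-2-ol or from 5-methylhex-4-enoic acid.
Assumption: the (S,S) antipode of the ligand in step 6 is taken to give the R acid; if the sense of induction proves opposite, the (R,R) antipode is used with no other change.
Remark: in 15, 16, 17 and 19 the stereo-elements that disappear on aromatisation (C2 epimers, enol ether geometry, ring sp3 centres) are left open in the SMILES.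

Step 1
Reactants: 1 2,4,6-trihydroxybenzaldehyde
Product: 2 2-hydroxy-4,6-bis(methoxymethoxy)benzaldehyde
Conditions: MOMCl (2.1 equiv), i-Pr2NEt, CH2Cl2, 0 to 23 °C
Reagents that add atoms: chloromethyl methyl ether, COCCl
Why: Acetal protection by O-alkylation; the two hydroxyls that are not hydrogen-bonded to the formyl group should react first, leaving the chelated C2 hydroxyl free.

Step 2
Reactants: 2 2-hydroxy-4,6-bis(methoxymethoxy)benzaldehyde; 3 tert-butyl (2-methylbut-3-en-2-yl) carbonate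
Product: 4 2-[(2-methylbut-3-en-2-yl)oxy]-4,6-bis(methoxymethoxy)benzaldehyde
Conditions: Pd(PPh3)4 (zerovalent palladium, 5 mol %), THF, 0 to 23 °C
Reagents that add atoms: none
Why: Tsuji–Trost O-allylation; under kinetic control the phenoxide should attack the more substituted terminus of the 1,1-dimethylallyl palladium complex and give the tertiary ether.

Step 3
Reactants: 4 2-[(2-methylbut-3-en-2-yl)oxy]-4,6-bis(methoxymethoxy)benzaldehyde
Product: 5 2-hydroxy-4,6-bis(methoxymethoxy)-3-(3-methylbut-2-en-1-yl)benzaldehyde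
Conditions: toluene, 110 °C
Reagents that add atoms: none
Why: Aromatic Claisen rearrangement ([3,3] shift, then enolisation); C3 is the only ortho position that can re-aromatise, so the prenyl group should arrive there, next to the oxygen that becomes the methoxy group.

Step 4
Reactants: 5 2-hydroxy-4,6-bis(methoxymethoxy)-3-(3-methylbut-2-en-1-yl)benzaldehyde
Product: 6 2-methoxy-4,6-bis(methoxymethoxy)-3-(3-methylbut-2-en-1-yl)benzaldehyde
Conditions: MeI, K2CO3, DMF, 40 °C
Reagents that add atoms: iodomethane, CI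
Why: Williamson O-methylation of the only free phenol.

Step 5
Reactants: 6 2-methoxy-4,6-bis(methoxymethoxy)-3-(3-methylbut-2-en-1-yl)benzaldehyde; 7 dimethyl succinate
Product: 8 (E)-3-(methoxycarbonyl)-4-[2-methoxy-4,6-bis(methoxymethoxy)-3-(3-methylbut-2-en-1-yl)phenyl]but-3-enoic acid
Conditions: KOt-Bu, t-BuOH/THF, 50 °C; then cold 1 M HCl to pH 3
Reagents that add atoms: none
Why: Stobbe condensation (aldol addition, lactonisation, E1cB ring opening) should give the half-ester with the aryl group trans to the ester and the two carboxyl groups differentiated.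

Step 6
Reactants: 8 (E)-3-(methoxycarbonyl)-4-[2-methoxy-4,6-bis(methoxymethoxy)-3-(3-methylbut-2-en-1-yl)phenyl]but-3-enoic acid
Product: 9 (3R)-3-(methoxycarbonyl)-4-[2-methoxy-4,6-bis(methoxymethoxy)-3-(3-methylbut-2-en-1-yl)phenyl]butanoic acid
Conditions: [Rh(cod)((S,S)-Et-DuPhos)]BF4 (1 mol %), H2 (5 bar), MeOH, 23 °C
Reagents that add atoms: none
Why: Asymmetric hydrogenation of an itaconate-type half-ester; carboxylate and alkene chelate cationic monovalent rhodium, the bisphospholane selects the alkene face and sets the R centre, and the non-chelating prenyl alkene should not be reduced.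

Step 7
Reactants: 9 (3R)-3-(methoxycarbonyl)-4-[2-methoxy-4,6-bis(methoxymethoxy)-3-(3-methylbut-2-en-1-yl)phenyl]butanoic acid
Product: 11 (4R)-4-{[4,6-dihydroxy-2-methoxy-3-(3-methylbut-2-en-1-yl)phenyl]methyl}oxolan-2-one, via hydroxy acid 10 (not isolated)
Conditions: LiBH4 (3 equiv), THF, 0 to 23 °C; then 3 M HCl, MeOH, 45 °C
Reagents that add atoms: none
Why: Chemoselective borohydride reduction of the ester beside the lithium carboxylate, then acid-promoted lactonisation and cleavage of both acetals in the same flask; the stereocentre is not touched.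

Step 8
Reactants: 11 (4R)-4-{[4,6-dihydroxy-2-methoxy-3-(3-methylbut-2-en-1-yl)phenyl]methyl}oxolan-2-one
Product: 12 (3R)-3-{[4,6-dihydroxy-2-methoxy-3-(3-methylbut-2-en-1-yl)phenyl]methyl}-4-hydroxy-N-methoxy-N-methylbutanamide
Conditions: MeNH(OMe)·HCl (6 equiv), AlMe3 (6 equiv), CH2Cl2, 0 to 23 °C; aqueous KNaC4H4O6
Reagents that add atoms: N,O-dimethylhydroxylamine hydrochloride, CNOC.Cl
Why: Aminolysis of the lactone by the aluminium amide (Weinreb amide formation) frees the primary alcohol and turns the carboxyl group into an acyl donor that does not over-add.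

Step 9
Reactants: 12 (3R)-3-{[4,6-dihydroxy-2-methoxy-3-(3-methylbut-2-en-1-yl)phenyl]methyl}-4-hydroxy-N-methoxy-N-methylbutanamide
Product: 13 2-[(3R)-7-hydroxy-5-methoxy-6-(3-methylbut-2-en-1-yl)-3,4-dihydro-2H-chromen-3-yl]-N-methoxy-N-methylacetamide
Conditions: PPh3, DIAD, THF, 0 °C
Reagents that add atoms: none
Why: Mitsunobu etherification; only the phenol ortho to the benzylic carbon can reach the activated primary carbon (6-exo-tet), so the chroman should close while the other phenol stays free, and the stereocentre is not the reacting carbon.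

Step 10
Reactants: 13 2-[(3R)-7-hydroxy-5-methoxy-6-(3-methylbut-2-en-1-yl)-3,4-dihydro-2H-chromen-3-yl]-N-methoxy-N-methylacetamide; 14 ethyl 5-methylhex-4-enoate
Product: 15 ethyl 4-[(3R)-7-hydroxy-5-methoxy-6-(3-methylbut-2-en-1-yl)-3,4-dihydro-2H-chromen-3-yl]-2-(3-methylbut-2-en-1-yl)-3-oxobutanoate (both C2 epimers)
Conditions: LiN(i-Pr)2 (3.5 equiv), 14 (3.5 equiv), THF, −78 °C; then 13, −78 to −20 °C; aqueous NH4Cl
Reagents that add atoms: none
Why: Crossed Claisen-type acylation of the ester enolate by the Weinreb amide, whose chelated tetrahedral intermediate prevents over-addition; one equivalent of enolate is spent on the phenol.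

Step 11
Reactants: 15 ethyl 4-[(3R)-7-hydroxy-5-methoxy-6-(3-methylbut-2-en-1-yl)-3,4-dihydro-2H-chromen-3-yl]-2-(3-methylbut-2-en-1-yl)-3-oxobutanoate
Product: 17 (3R)-3-[4-ethoxy-3-(3-methylbut-2-en-1-yl)-2,4-bis(trimethylsilyloxy)buta-1,3-dien-1-yl]-5-methoxy-6-(3-methylbut-2-en-1-yl)-7-(trimethylsilyloxy)-3,4-dihydro-2H-chromene, via silyl enol ether 16 (not isolated)
Conditions: Me3SiOTf (3.6 equiv), Et3N (4.5 equiv), Et2O, 0 to 23 °C; ether layer decanted and concentrated under argon, used at once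
Reagents that add atoms: trimethylsilyl trifluoromethanesulfonate, C[Si](C)(C)OS(=O)(=O)C(F)(F)F
Why: Double O-silylation of a β-keto ester (silyl enol ether, then vinylogous deprotonation to the silyl ketene acetal); the phenol is silylated too, which serves as its temporary protection.

Step 12
Reactants: 17 (3R)-3-[4-ethoxy-3-(3-methylbut-2-en-1-yl)-2,4-bis(trimethylsilyloxy)buta-1,3-dien-1-yl]-5-methoxy-6-(3-methylbut-2-en-1-yl)-7-(trimethylsilyloxy)-3,4-dihydro-2H-chromene; 18 3-butyn-2-one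
Product: 20 1-{2,4-dihydroxy-5-[(3R)-7-hydroxy-5-methoxy-6-(3-methylbut-2-en-1-yl)-3,4-dihydro-2H-chromen-3-yl]-3-(3-methylbut-2-en-1-yl)phenyl}ethan-1-one, via cycloadduct 19 (not isolated)
Conditions: 18 (3 equiv), toluene, 23 to 80 °C, sealed tube; then 1 M HCl, THF, 23 °C
Reagents that add atoms: none
Why: The electron-rich ketene-acetal diene 17 and the ynone 18 should combine in a normal-electron-demand [4+2] cycloaddition (concerted but asynchronous, bonding leading at the unoxygenated diene terminus), the closest known reaction type being the Diels–Alder reaction of 1-alkoxy-1,3-bis(silyloxy)butadienes with acetylenic ketones and esters followed by aromatisation. The six-membered carbocycle closes by suprafacial [4+2] addition, which forms the bond between the diene terminus attached to chroman C3 and the alkyne CH together with the bond between the ketene-acetal carbon and the acetyl-bearing alkyne carbon. No new stereocentre survives, because aqueous acid hydrolyses the silyl ethyl ketal of 19 and the dienone tautomerises to the phenol with loss of ethanol and the silyl groups; chroman C3 is not alpha to a carbonyl group and keeps its R configuration. The step needs regioselectivity, secured by the three oxygen donors that put the largest HOMO coefficient on the unoxygenated diene terminus, which therefore bonds to the electrophilic beta carbon of the ynone and leaves the acetyl group next to the new phenol. It also needs chemoselectivity over the two prenyl alkenes, which are unactivated and should not compete as dienophiles.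

Step 13
Reactants: 20 1-{2,4-dihydroxy-5-[(3R)-7-hydroxy-5-methoxy-6-(3-methylbut-2-en-1-yl)-3,4-dihydro-2H-chromen-3-yl]-3-(3-methylbut-2-en-1-yl)phenyl}ethan-1-one
Product: 23 2-hydroxy-5-[(3R)-7-hydroxy-5-methoxy-6-(3-methylbut-2-en-1-yl)-3,4-dihydro-2H-chromen-3-yl]-3-(3-methylbut-2-en-1-yl)cyclohexa-2,5-diene-1,4-dione (CNP0148998.1), via aryl acetate 21 (not isolated), via benzenetriol 22 (not isolated)
Conditions: 30% H2O2 (1.1 equiv), 2 M NaOH, THF/H2O, 0 °C, argon; Na2SO3; phosphate buffer pH 7, O2 (air), 23 °C; then HCl to pH 4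
Reagents that add atoms: hydrogen peroxide, OO
Why: Dakin oxidation (hydroperoxide addition to the ketone, migration of the electron-rich aryl group, saponification of the aryl acetate) followed by autoxidation of the hydroxyhydroquinone, which is far more easily oxidised than the ring A phenol, to the 2-hydroxy-1,4-benzoquinone.

Compound list
1 | 2,4,6-trihydroxybenzaldehyde | O=Cc1c(O)cc(O)cc1O | starting material
2 | 2-hydroxy-4,6-bis(methoxymethoxy)benzaldehyde | O=Cc1c(O)cc(OCOC)cc1OCOC | intermediate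
3 | tert-butyl (2-methylbut-3-en-2-yl) carbonate | CC(C)(C)OC(=O)OC(C)(C)C=C | starting material
4 | 2-[(2-methylbut-3-en-2-yl)oxy]-4,6-bis(methoxymethoxy)benzaldehyde | O=Cc1c(OC(C)(C)C=C)cc(OCOC)cc1OCOC | intermediate
5 | 2-hydroxy-4,6-bis(methoxymethoxy)-3-(3-methylbut-2-en-1-yl)benzaldehyde | O=Cc1c(O)c(CC=C(C)C)c(OCOC)cc1OCOC | intermediate
6 | 2-methoxy-4,6-bis(methoxymethoxy)-3-(3-methylbut-2-en-1-yl)benzaldehyde | O=Cc1c(OC)c(CC=C(C)C)c(OCOC)cc1OCOC | intermediate
7 | dimethyl succinate | COC(=O)CCC(=O)OC | starting material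
8 | (E)-3-(methoxycarbonyl)-4-[2-methoxy-4,6-bis(methoxymethoxy)-3-(3-methylbut-2-en-1-yl)phenyl]but-3-enoic acid | COC(=O)/C(=C/c1c(OC)c(CC=C(C)C)c(OCOC)cc1OCOC)CC(=O)O | intermediate
9 | (3R)-3-(methoxycarbonyl)-4-[2-methoxy-4,6-bis(methoxymethoxy)-3-(3-methylbut-2-en-1-yl)phenyl]butanoic acid | COC(=O)[C@H](Cc1c(OC)c(CC=C(C)C)c(OCOC)cc1OCOC)CC(=O)O | intermediate
10 | (3R)-4-hydroxy-3-{[2-methoxy-4,6-bis(methoxymethoxy)-3-(3-methylbut-2-en-1-yl)phenyl]methyl}butanoic acid (hydroxy acid) | OC[C@H](Cc1c(OC)c(CC=C(C)C)c(OCOC)cc1OCOC)CC(=O)O | intermediate (not isolated)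
11 | (4R)-4-{[4,6-dihydroxy-2-methoxy-3-(3-methylbut-2-en-1-yl)phenyl]methyl}oxolan-2-one | O=C1C[C@@H](Cc2c(OC)c(CC=C(C)C)c(O)cc2O)CO1 | intermediate
12 | (3R)-3-{[4,6-dihydroxy-2-methoxy-3-(3-methylbut-2-en-1-yl)phenyl]methyl}-4-hydroxy-N-methoxy-N-methylbutanamide | CON(C)C(=O)C[C@@H](Cc1c(OC)c(CC=C(C)C)c(O)cc1O)CO | intermediate
13 | 2-[(3R)-7-hydroxy-5-methoxy-6-(3-methylbut-2-en-1-yl)-3,4-dihydro-2H-chromen-3-yl]-N-methoxy-N-methylacetamide | COc1c(CC=C(C)C)c(O)cc2c1C[C@H](CC(=O)N(C)OC)CO2 | intermediate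
14 | ethyl 5-methylhex-4-enoate | CCOC(=O)CCC=C(C)C | starting material
15 | ethyl 4-[(3R)-7-hydroxy-5-methoxy-6-(3-methylbut-2-en-1-yl)-3,4-dihydro-2H-chromen-3-yl]-2-(3-methylbut-2-en-1-yl)-3-oxobutanoate | COc1c(CC=C(C)C)c(O)cc2c1C[C@H](CC(=O)C(CC=C(C)C)C(=O)OCC)CO2 | intermediate
16 | ethyl 4-[(3R)-5-methoxy-6-(3-methylbut-2-en-1-yl)-7-(trimethylsilyloxy)-3,4-dihydro-2H-chromen-3-yl]-2-(3-methylbut-2-en-1-yl)-3-(trimethylsilyloxy)but-2-enoate (silyl enol ether) | COc1c(CC=C(C)C)c(O[Si](C)(C)C)cc2c1C[C@H](CC(O[Si](C)(C)C)=C(CC=C(C)C)C(=O)OCC)CO2 | intermediate (not isolated)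
17 | (3R)-3-[4-ethoxy-3-(3-methylbut-2-en-1-yl)-2,4-bis(trimethylsilyloxy)buta-1,3-dien-1-yl]-5-methoxy-6-(3-methylbut-2-en-1-yl)-7-(trimethylsilyloxy)-3,4-dihydro-2H-chromene | COc1c(CC=C(C)C)c(O[Si](C)(C)C)cc2c1C[C@H](C=C(O[Si](C)(C)C)C(CC=C(C)C)=C(OCC)O[Si](C)(C)C)CO2 | intermediate
18 | 3-butyn-2-one | CC(=O)C#C | starting material
19 | 1-[6-ethoxy-5-(3-methylbut-2-en-1-yl)-4,6-bis(trimethylsilyloxy)-3-(chroman-3-yl)cyclohexa-1,4-dien-1-yl]ethan-1-one, chroman as in 17 (cycloadduct) | COc1c(CC=C(C)C)c(O[Si](C)(C)C)cc2c1C[C@H](C1C=C(C(C)=O)C(OCC)(O[Si](C)(C)C)C(CC=C(C)C)=C1O[Si](C)(C)C)CO2 | intermediate (not isolated)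
20 | 1-{2,4-dihydroxy-5-[(3R)-7-hydroxy-5-methoxy-6-(3-methylbut-2-en-1-yl)-3,4-dihydro-2H-chromen-3-yl]-3-(3-methylbut-2-en-1-yl)phenyl}ethan-1-one | COc1c(CC=C(C)C)c(O)cc2c1C[C@H](c1cc(C(C)=O)c(O)c(CC=C(C)C)c1O)CO2 | intermediate
21 | 2,4-dihydroxy-5-[(3R)-7-hydroxy-5-methoxy-6-(3-methylbut-2-en-1-yl)-3,4-dihydro-2H-chromen-3-yl]-3-(3-methylbut-2-en-1-yl)phenyl acetate (aryl acetate) | COc1c(CC=C(C)C)c(O)cc2c1C[C@H](c1cc(OC(C)=O)c(O)c(CC=C(C)C)c1O)CO2 | intermediate (not isolated)
22 | 5-[(3R)-7-hydroxy-5-methoxy-6-(3-methylbut-2-en-1-yl)-3,4-dihydro-2H-chromen-3-yl]-3-(3-methylbut-2-en-1-yl)benzene-1,2,4-triol (benzenetriol) | COc1c(CC=C(C)C)c(O)cc2c1C[C@H](c1cc(O)c(O)c(CC=C(C)C)c1O)CO2 | intermediate (not isolated)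
23 | 2-hydroxy-5-[(3R)-7-hydroxy-5-methoxy-6-(3-methylbut-2-en-1-yl)-3,4-dihydro-2H-chromen-3-yl]-3-(3-methylbut-2-en-1-yl)cyclohexa-2,5-diene-1,4-dione (CNP0148998.1) | COc1c(CC=C(C)C)c(O)cc2c1C[C@H](C1=CC(=O)C(O)=C(CC=C(C)C)C1=O)CO2 | target

Total step count: 13. Longest linear sequence: 13 steps (from 1; compounds 3, 7, 14 and 18 enter as purchased building blocks).

Steps most likely to fail

Step 12 (key step). The tetrasubstituted acyclic diene may fail to reach the s-cis conformation, so that protodesilylation, or stepwise conjugate addition without ring closure, outruns the cycloaddition. The fallback is an Alder–Rickert reaction in which the diene is locked s-cis in a ring and the same two ring bonds are formed; it sets out from 13 and comes back at 20. MeMgBr (THF, 0 °C) should convert 13 into the methyl ketone 1-[(3R)-7-hydroxy-5-methoxy-6-(3-methylbut-2-en-1-yl)-3,4-dihydro-2H-chromen-3-yl]propan-2-one F1. A one-pot Michael addition to methyl acrylate and Claisen cyclisation (KOt-Bu, THF) should give the 4-substituted cyclohexane-1,3-dione F2. Palladium-catalysed C-prenylation between the carbonyl groups (methyl 3-methylbut-2-en-1-yl carbonate, Pd(PPh3)4, THF) should give the 2-prenyl dione F3, and Me3SiOTf/Et3N the cyclic 1,3-bis(trimethylsilyloxy)cyclohexa-1,3-diene F4. Heating F4 with 18 (xylene, 150 °C) should give the bicyclo[2.2.2]octadiene F5, which loses ethene by retro-Diels–Alder reaction and gives 20 on work-up with 1 M HCl.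

Step 13. The hydroxyquinone, once formed, may be attacked by alkaline hydroperoxide (epoxidation, ring contraction of the Hooker type), or aryl migration in the chelated ketone may be too slow. The fallback avoids peroxide and introduces the last oxygen by phenol oxidation; it sets out from 17 and comes back at 23. Cycloaddition of 17 with phenyl vinyl sulfoxide as an ethyne equivalent (toluene, 110 °C) should give the sulfinylcyclohexene F6, which loses benzenesulfenic acid on heating and is aromatised by 1 M HCl in THF to the resorcinol (3R)-3-[2,4-dihydroxy-3-(3-methylbut-2-en-1-yl)phenyl]-5-methoxy-6-(3-methylbut-2-en-1-yl)-3,4-dihydro-2H-chromen-7-ol F7. Oxidation with (KSO3)2NO (KH2PO4 buffer, aqueous acetone, 0 °C) at the free position para to the C2′ hydroxyl should then give 23; ring A has no free para position and should react more slowly.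

Step 6. Hydrogen delivery to the hindered 2,6-disubstituted arylidene may be slow or poorly face-selective, or the prenyl group may be partly saturated. The fallback replaces catalytic hydrogenation by an auxiliary-controlled alkylation; it sets out from 6 and comes back at 11. Reductive alkylation of Meldrum's acid with 6 (Hantzsch ester, L-proline, EtOH, 23 °C) should give the 5-benzyl Meldrum's acid F8, and hydrolysis with decarboxylation (pyridine/H2O, 100 °C) the 3-arylpropanoic acid F9. Acylation of lithiated (S)-4-benzyl-1,3-oxazolidin-2-one through the pivaloyl mixed anhydride (t-BuCOCl, Et3N; then n-BuLi, THF, −78 °C) should give the imide F10. Evans alkylation (NaN(SiMe3)2, BrCH2CO2t-Bu, THF, −78 °C), in which the electrophile enters anti to the benzyl group of the auxiliary, should give the R succinate F11. LiBH4 (THF, 1 equiv MeOH, 0 °C) should remove the auxiliary reductively and give the hydroxy tert-butyl ester F12, which 3 M HCl in MeOH (45 °C) converts into lactone 11.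

Further compounds
F1 | step 12 | 1-[(3R)-7-hydroxy-5-methoxy-6-(3-methylbut-2-en-1-yl)-3,4-dihydro-2H-chromen-3-yl]propan-2-one | COc1c(CC=C(C)C)c(O)cc2c1C[C@H](CC(C)=O)CO2
F2 | step 12 | 4-[(3R)-7-hydroxy-5-methoxy-6-(3-methylbut-2-en-1-yl)-3,4-dihydro-2H-chromen-3-yl]cyclohexane-1,3-dione | COc1c(CC=C(C)C)c(O)cc2c1C[C@H](C1CCC(=O)CC1=O)CO2
F3 | step 12 | 4-[(3R)-7-hydroxy-5-methoxy-6-(3-methylbut-2-en-1-yl)-3,4-dihydro-2H-chromen-3-yl]-2-(3-methylbut-2-en-1-yl)cyclohexane-1,3-dione | COc1c(CC=C(C)C)c(O)cc2c1C[C@H](C1CCC(=O)C(CC=C(C)C)C1=O)CO2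
F4 | step 12 | (3R)-3-[3-(3-methylbut-2-en-1-yl)-2,4-bis(trimethylsilyloxy)cyclohexa-1,3-dien-1-yl]-5-methoxy-6-(3-methylbut-2-en-1-yl)-7-(trimethylsilyloxy)-3,4-dihydro-2H-chromene | COc1c(CC=C(C)C)c(O[Si](C)(C)C)cc2c1C[C@H](C1=C(O[Si](C)(C)C)C(CC=C(C)C)=C(O[Si](C)(C)C)CC1)CO2
F5 | step 12 | 1-[6-(3-methylbut-2-en-1-yl)-1,5-bis(trimethylsilyloxy)-4-(chroman-3-yl)bicyclo[2.2.2]octa-2,5-dien-2-yl]ethan-1-one, chroman as in F4 | COc1c(CC=C(C)C)c(O[Si](C)(C)C)cc2c1C[C@H](C13CCC(O[Si](C)(C)C)(C(C(C)=O)=C1)C(CC=C(C)C)=C3O[Si](C)(C)C)CO2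
F6 | step 13 | (3R)-3-[4-ethoxy-3-(3-methylbut-2-en-1-yl)-5-(phenylsulfinyl)-2,4-bis(trimethylsilyloxy)cyclohex-2-en-1-yl]-5-methoxy-6-(3-methylbut-2-en-1-yl)-7-(trimethylsilyloxy)-3,4-dihydro-2H-chromene | COc1c(CC=C(C)C)c(O[Si](C)(C)C)cc2c1C[C@H](C1CC(S(=O)c3ccccc3)C(OCC)(O[Si](C)(C)C)C(CC=C(C)C)=C1O[Si](C)(C)C)CO2
F7 | step 13 | (3R)-3-[2,4-dihydroxy-3-(3-methylbut-2-en-1-yl)phenyl]-5-methoxy-6-(3-methylbut-2-en-1-yl)-3,4-dihydro-2H-chromen-7-ol | COc1c(CC=C(C)C)c(O)cc2c1C[C@H](c1ccc(O)c(CC=C(C)C)c1O)CO2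
F8 | step 6 | 5-{[2-methoxy-4,6-bis(methoxymethoxy)-3-(3-methylbut-2-en-1-yl)phenyl]methyl}-2,2-dimethyl-1,3-dioxane-4,6-dione | CC1(C)OC(=O)C(Cc2c(OC)c(CC=C(C)C)c(OCOC)cc2OCOC)C(=O)O1
F9 | step 6 | 3-[2-methoxy-4,6-bis(methoxymethoxy)-3-(3-methylbut-2-en-1-yl)phenyl]propanoic acid | OC(=O)CCc1c(OC)c(CC=C(C)C)c(OCOC)cc1OCOC
F10 | step 6 | (4S)-4-benzyl-3-{3-[2-methoxy-4,6-bis(methoxymethoxy)-3-(3-methylbut-2-en-1-yl)phenyl]propanoyl}-1,3-oxazolidin-2-one | O=C(CCc1c(OC)c(CC=C(C)C)c(OCOC)cc1OCOC)N1[C@@H](Cc2ccccc2)COC1=O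
F11 | step 6 | tert-butyl (3R)-4-[(4S)-4-benzyl-2-oxo-1,3-oxazolidin-3-yl]-3-{[2-methoxy-4,6-bis(methoxymethoxy)-3-(3-methylbut-2-en-1-yl)phenyl]methyl}-4-oxobutanoate | CC(C)(C)OC(=O)C[C@@H](Cc1c(OC)c(CC=C(C)C)c(OCOC)cc1OCOC)C(=O)N1[C@@H](Cc2ccccc2)COC1=O
F12 | step 6 | tert-butyl (3R)-4-hydroxy-3-{[2-methoxy-4,6-bis(methoxymethoxy)-3-(3-methylbut-2-en-1-yl)phenyl]methyl}butanoate | CC(C)(C)OC(=O)C[C@@H](Cc1c(OC)c(CC=C(C)C)c(OCOC)cc1OCOC)CO
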